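The route rests on cutting C14–C15, where the methyl-bearing sp2 carbon C14 of the (E)-trisubstituted C13=C14 alkene (side chain on C9 of ring B; labdane-type numbering) meets the allylic CH2 C15. A Zweifel olefination unites a vinyllithium and a homogeranyl pinacolboronate: iodine-triggered 1,2-shift of C15 from boron to C14 and anti elimination forge the bond and convert the easily made (Z)-iodoalkene into the (E)-alkene in one operation. The precursor is a (Z)-2-iodo-2-alkene on the cis-fused decalin, in which C5 stems from (R)-α-ionone, C8 from Sharpless epoxidation, C10 from a Heck closure of ring B and C9 from hydroxyl-directed hydrogenation.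

Key step: step 15

Numbering used below: ring A = C1–C5, C10; ring B = C5–C10; C4 carries two methyls, C10 one, C8 the carbinol; the side chain runs C11–C22 from C9.

Remark on the chemistry: the target is the (1R,2R,4aR,8aS) isomer, a cis-fused decalin (H on C5 and CH3 on C10 on the same face, i.e. the C5 epimer of the usual labdane pattern), so the ring system is built de novo; (R)-α-ionone is assumed to be purchasable in enantiopure form.

Step 1
Reactants: 1 (3E)-4-[(1R)-2,6,6-trimethylcyclohex-2-en-1-yl]but-3-en-2-one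
Product: 2 4-[(1R)-2,6,6-trimethylcyclohex-2-en-1-yl]butan-2-one
Conditions: H2 (35 atm), [(Ph3P)CuH]6 (cat.), PPh3, t-BuOH, benzene, rt
Reagents that add atoms: none
Why: Copper hydride catalysed conjugate reduction delivers hydride only to the β-carbon of the enone, so the trisubstituted ring alkene and the C5 stereocenter should stay untouched.

Step 2
Reactants: 2 4-[(1R)-2,6,6-trimethylcyclohex-2-en-1-yl]butan-2-one
Product: 3 ethyl (2E)-3-methyl-5-[(1R)-2,6,6-trimethylcyclohex-2-en-1-yl]pent-2-enoate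
Conditions: (EtO)2P(O)CH2CO2Et, NaH, THF, 0 °C to reflux
Reagents that add atoms: triethyl phosphonoacetate (CCOC(=O)CP(=O)(OCC)OCC)
Why: Horner–Wadsworth–Emmons olefination of the methyl ketone should place the ester trans to the longer chain (E), the minor Z isomer being removed by chromatography.

Step 3
Reactants: 3 ethyl (2E)-3-methyl-5-[(1R)-2,6,6-trimethylcyclohex-2-en-1-yl]pent-2-enoate
Product: 4 (2E)-3-methyl-5-[(1R)-2,6,6-trimethylcyclohex-2-en-1-yl]pent-2-en-1-ol
Conditions: DIBAL-H, CH2Cl2, −78 °C to 0 °C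
Reagents that add atoms: none
Why: 1,2-Reduction of the enoate with an aluminium hydride gives the allylic alcohol without touching either alkene.

Step 4
Reactants: 4 (2E)-3-methyl-5-[(1R)-2,6,6-trimethylcyclohex-2-en-1-yl]pent-2-en-1-ol
Product: 5 [(2R,3R)-3-methyl-3-{2-[(1R)-2,6,6-trimethylcyclohex-2-en-1-yl]ethyl}oxiran-2-yl]methanol
Conditions: Ti(OiPr)4, D-(−)-diethyl tartrate, t-BuOOH, 4 Å MS, CH2Cl2, −20 °C
Reagents that add atoms: tert-butyl hydroperoxide (CC(C)(C)OO)
Why: Sharpless asymmetric epoxidation delivers oxygen to one face of the allylic alcohol under reagent control, which sets C8 (R) and C9 independently of C5, while the isolated ring alkene is not touched.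

Step 5
Reactants: 5 [(2R,3R)-3-methyl-3-{2-[(1R)-2,6,6-trimethylcyclohex-2-en-1-yl]ethyl}oxiran-2-yl]methanol
Product: 6 (2R,3S)-3-(chloromethyl)-2-methyl-2-{2-[(1R)-2,6,6-trimethylcyclohex-2-en-1-yl]ethyl}oxirane
Conditions: PPh3, CCl4, NaHCO3, reflux
Reagents that add atoms: carbon tetrachloride (ClC(Cl)(Cl)Cl)
Why: Appel chlorination converts the primary alcohol under neutral conditions and leaves the epoxide and both stereocenters intact.

Step 6
Reactants: 6 (2R,3S)-3-(chloromethyl)-2-methyl-2-{2-[(1R)-2,6,6-trimethylcyclohex-2-en-1-yl]ethyl}oxirane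
Product: 8 (5R)-5-methyl-7-[(1R)-2,6,6-trimethylcyclohex-2-en-1-yl]hept-3-yne-1,5-diol, via dilithium alkynide alkoxide 7 (not isolated)
Conditions: n-BuLi (3.3 equiv), THF, −35 °C; then ethylene oxide, HMPA, −35 °C to rt; aq. NH4Cl
Reagents that add atoms: ethylene oxide (C1CO1)
Why: Base-induced fragmentation of the 2,3-epoxy chloride (α-deprotonation, epoxide opening to a chloroallyl alkoxide, dehydrochlorination) gives the tertiary propargylic alkoxide with the C8–O bond untouched, and the acetylide formed by the third equivalent of base opens ethylene oxide to add C12 and C13.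

Step 7
Reactants: 8 (5R)-5-methyl-7-[(1R)-2,6,6-trimethylcyclohex-2-en-1-yl]hept-3-yne-1,5-diol
Product: 9 (3R)-3-methyl-7-[(triethylsilyl)oxy]-1-[(1R)-2,6,6-trimethylcyclohex-2-en-1-yl]hept-4-yn-3-ol
Conditions: TESCl, imidazole, CH2Cl2, 0 °C
Reagents that add atoms: chlorotriethylsilane (CC[Si](Cl)(CC)CC)
Why: Silylation is selective for the primary alcohol, since the tertiary propargylic alcohol is far more hindered and must stay free as a directing group.

Step 8
Reactants: 9 (3R)-3-methyl-7-[(triethylsilyl)oxy]-1-[(1R)-2,6,6-trimethylcyclohex-2-en-1-yl]hept-4-yn-3-ol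
Product: 11 (3R,4Z)-4-iodo-3-methyl-7-[(triethylsilyl)oxy]-1-[(1R)-2,6,6-trimethylcyclohex-2-en-1-yl]hept-4-en-3-ol, via vinylstannane 10 (not isolated)
Conditions: Bu3SnH, [Cp*RuCl]4 (cat.), CH2Cl2, rt; then I2, CH2Cl2, 0 °C
Reagents that add atoms: iodine (II)
Why: Hydroxyl-directed ruthenium-catalysed trans-hydrostannation should put tin on the alkyne carbon next to the free carbinol (C9), and iododestannylation with retention then gives the 2-iodoalkene needed for ring closure.

Step 9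
Reactants: 11 (3R,4Z)-4-iodo-3-methyl-7-[(triethylsilyl)oxy]-1-[(1R)-2,6,6-trimethylcyclohex-2-en-1-yl]hept-4-en-3-ol
Product: 12 (1E,2R,4aR,8aS)-2,5,5,8a-tetramethyl-1-{3-[(triethylsilyl)oxy]propylidene}-1,2,3,4,4a,5,6,8a-octahydronaphthalen-2-ol
Conditions: Pd(OAc)2 (10 mol %), PPh3, Ag2CO3, MeCN, 80 °C
Reagents that add atoms: none
Why: Intramolecular Heck reaction: after oxidative addition to zerovalent palladium, the vinylpalladium adds syn across the C10=C1 bond in a 6-exo-trig mode from the face on which the C5 tether sits (axial attack with a gauche tether), which makes C10 quaternary with CH3 syn to H on C5 (cis ring fusion), and β-hydride elimination toward C2 releases the catalyst.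

Step 10
Reactants: 12 (1E,2R,4aR,8aS)-2,5,5,8a-tetramethyl-1-{3-[(triethylsilyl)oxy]propylidene}-1,2,3,4,4a,5,6,8a-octahydronaphthalen-2-ol
Product: 13 (1R,2R,4aR,8aS)-2,5,5,8a-tetramethyl-1-{3-[(triethylsilyl)oxy]propyl}decahydronaphthalen-2-ol
Conditions: H2 (1 atm), [Ir(cod)(PCy3)(py)]PF6 (5 mol %), CH2Cl2, rt
Reagents that add atoms: none
Why: Hydroxyl-directed hydrogenation: the cationic iridium catalyst binds the free tertiary allylic alcohol on C8 and delivers hydrogen to the same face of the exocyclic C9=C11 bond, which sets C9 (H syn to OH, side chain anti), and it also saturates the C1=C2 bond.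

Step 11
Reactants: 13 (1R,2R,4aR,8aS)-2,5,5,8a-tetramethyl-1-{3-[(triethylsilyl)oxy]propyl}decahydronaphthalen-2-ol
Product: 14 triethyl{[(1R,2R,4aR,8aS)-2,5,5,8a-tetramethyl-1-{3-[(triethylsilyl)oxy]propyl}decahydronaphthalen-2-yl]oxy}silane
Conditions: TESOTf, 2,6-lutidine, CH2Cl2, −78 °C to 0 °C
Reagents that add atoms: triethylsilyl trifluoromethanesulfonate (CC[Si](CC)(CC)OS(=O)(=O)C(F)(F)F)
Why: The silyl triflate is reactive enough to silylate the hindered tertiary alcohol, which masks it for the organolithium and iodine chemistry to come.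

Step 12
Reactants: 14 triethyl{[(1R,2R,4aR,8aS)-2,5,5,8a-tetramethyl-1-{3-[(triethylsilyl)oxy]propyl}decahydronaphthalen-2-yl]oxy}silane
Product: 15 3-[(1R,2R,4aR,8aS)-2,5,5,8a-tetramethyl-2-[(triethylsilyl)oxy]decahydronaphthalen-1-yl]propanal
Conditions: (COCl)2, DMSO, CH2Cl2, −78 °C to −30 °C; then Et3N, to rt
Reagents that add atoms: none
Why: Swern oxidation applied directly to the primary triethylsilyl ether: activated DMSO cleaves the unhindered Si–O bond and oxidises C13 to the aldehyde, while the hindered tertiary silyl ether should survive.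

Step 13
Reactants: 15 3-[(1R,2R,4aR,8aS)-2,5,5,8a-tetramethyl-2-[(triethylsilyl)oxy]decahydronaphthalen-1-yl]propanal
Product: 16 triethyl{[(1R,2R,4aR,8aS)-1-[(3Z)-4-iodopent-3-en-1-yl]-2,5,5,8a-tetramethyldecahydronaphthalen-2-yl]oxy}silane
Conditions: [Ph3PCH(I)CH3]I, NaHMDS, THF, −78 °C to −20 °C
Reagents that add atoms: (1-iodoethyl)triphenylphosphonium iodide (CC(I)[P+](c1ccccc1)(c1ccccc1)c1ccccc1.[I-])
Why: Stork–Zhao olefination (Wittig reaction of the α-iodoethylidene ylide) should give the 2-iodo-2-alkene with iodine cis to the chain (Z) under kinetic control.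

Step 14
Reactants: 17 (2E)-1-bromo-3,7-dimethylocta-2,6-diene (geranyl bromide); 18 bis(4,4,5,5-tetramethyl-1,3,2-dioxaborolan-2-yl)methane
Product: 19 2-[(3E)-4,8-dimethylnona-3,7-dien-1-yl]-4,4,5,5-tetramethyl-1,3,2-dioxaborolane
Conditions: NaOt-Bu, THF, rt
Reagents that add atoms: none
Why: Deborylative alkylation: alkoxide removes one boryl group of the geminal bis(boronate) and the resulting α-boryl carbanion displaces the primary allylic bromide in an SN2 reaction, leaving the (E)-alkene unchanged.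

Step 15
Reactants: 16 triethyl{[(1R,2R,4aR,8aS)-1-[(3Z)-4-iodopent-3-en-1-yl]-2,5,5,8a-tetramethyldecahydronaphthalen-2-yl]oxy}silane; 19 2-[(3E)-4,8-dimethylnona-3,7-dien-1-yl]-4,4,5,5-tetramethyl-1,3,2-dioxaborolane
Product: 23 triethyl{[(1R,2R,4aR,8aS)-2,5,5,8a-tetramethyl-1-[(3E,7E)-4,8,12-trimethyltrideca-3,7,11-trien-1-yl]decahydronaphthalen-2-yl]oxy}silane, via vinyllithium 20 (not isolated), via lithium boronate complex 21 (not isolated), via iodoboronate 22 (not isolated)
Conditions: t-BuLi (2.1 equiv), THF, −78 °C; 19, −78 °C to 0 °C; I2, MeOH, −78 °C; NaOMe, MeOH, −78 °C to rt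
Reagents that add atoms: none
Why: Iodine–lithium exchange with tert-butyllithium gives the vinyllithium 20 with retention (lithium cis to C12), which adds to boron of 19 to form the tetracoordinate boronate 21. Iodine activates the C13=C14 bond of this electron-rich complex and C15 migrates from boron to C14 anti to the new C13–I bond (1,2-metallate rearrangement), giving the β-iodoboronate 22. Methoxide then induces anti elimination of boron and iodine, so boron at C14 is replaced by C15 with inversion of alkene geometry and the (Z)-iodoalkene becomes the (13E)-alkene. The closest known reaction type is the Zweifel olefination in its boronic ester form, which is established for trisubstituted alkenes. No ring is closed and no stereocenter remains, since the two transient centers at C13 and C14 are destroyed in the elimination and both diastereomers of 22 converge on the same alkene. The selectivity needed is complete Z-to-E stereospecificity, secured by the anti-migration/anti-elimination sequence, and attack of iodine on the boronate rather than on the trisubstituted alkenes, secured by the low temperature and the silyl mask on the C8 alcohol.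

Step 16
Reactants: 23 triethyl{[(1R,2R,4aR,8aS)-2,5,5,8a-tetramethyl-1-[(3E,7E)-4,8,12-trimethyltrideca-3,7,11-trien-1-yl]decahydronaphthalen-2-yl]oxy}silane
Product: 24 (1R,2R,4aR,8aS)-2,5,5,8a-tetramethyl-1-[(3E,7E)-4,8,12-trimethyltrideca-3,7,11-trien-1-yl]decahydronaphthalen-2-ol
Conditions: TBAF, THF, 50 °C
Reagents that add atoms: none
Why: Fluoride cleaves the tertiary Si–O bond and touches neither the triene nor any stereocenter.

Compound list
1 | (3E)-4-[(1R)-2,6,6-trimethylcyclohex-2-en-1-yl]but-3-en-2-one, (R)-α-ionone | CC1=CCCC(C)(C)[C@H]1/C=C/C(C)=O | starting material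
2 | 4-[(1R)-2,6,6-trimethylcyclohex-2-en-1-yl]butan-2-one | CC1=CCCC(C)(C)[C@H]1CCC(C)=O | intermediate
3 | ethyl (2E)-3-methyl-5-[(1R)-2,6,6-trimethylcyclohex-2-en-1-yl]pent-2-enoate | CC1=CCCC(C)(C)[C@H]1CC/C(C)=C/C(=O)OCC | intermediate
4 | (2E)-3-methyl-5-[(1R)-2,6,6-trimethylcyclohex-2-en-1-yl]pent-2-en-1-ol | CC1=CCCC(C)(C)[C@H]1CC/C(C)=C/CO | intermediate
5 | [(2R,3R)-3-methyl-3-{2-[(1R)-2,6,6-trimethylcyclohex-2-en-1-yl]ethyl}oxiran-2-yl]methanol | CC1=CCCC(C)(C)[C@H]1CC[C@@]2(C)O[C@@H]2CO | intermediate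
6 | (2R,3S)-3-(chloromethyl)-2-methyl-2-{2-[(1R)-2,6,6-trimethylcyclohex-2-en-1-yl]ethyl}oxirane | CC1=CCCC(C)(C)[C@H]1CC[C@@]2(C)O[C@@H]2CCl | intermediate
7 | dilithium salt (alkynide and alkoxide) of (3R)-3-methyl-5-[(1R)-2,6,6-trimethylcyclohex-2-en-1-yl]pent-1-yn-3-ol | CC1=CCCC(C)(C)[C@H]1CC[C@@](C)(O[Li])C#C[Li] | intermediate (not isolated)
8 | (5R)-5-methyl-7-[(1R)-2,6,6-trimethylcyclohex-2-en-1-yl]hept-3-yne-1,5-diol | CC1=CCCC(C)(C)[C@H]1CC[C@@](C)(O)C#CCCO | intermediate
9 | (3R)-3-methyl-7-[(triethylsilyl)oxy]-1-[(1R)-2,6,6-trimethylcyclohex-2-en-1-yl]hept-4-yn-3-ol | CC1=CCCC(C)(C)[C@H]1CC[C@@](C)(O)C#CCCO[Si](CC)(CC)CC | intermediate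
10 | (3R,4Z)-3-methyl-4-(tributylstannyl)-7-[(triethylsilyl)oxy]-1-[(1R)-2,6,6-trimethylcyclohex-2-en-1-yl]hept-4-en-3-ol | CC1=CCCC(C)(C)[C@H]1CC[C@@](C)(O)/C(=C/CCO[Si](CC)(CC)CC)[Sn](CCCC)(CCCC)CCCC | intermediate (not isolated)
11 | (3R,4Z)-4-iodo-3-methyl-7-[(triethylsilyl)oxy]-1-[(1R)-2,6,6-trimethylcyclohex-2-en-1-yl]hept-4-en-3-ol | CC1=CCCC(C)(C)[C@H]1CC[C@@](C)(O)/C(I)=C/CCO[Si](CC)(CC)CC | intermediate
12 | (1E,2R,4aR,8aS)-2,5,5,8a-tetramethyl-1-{3-[(triethylsilyl)oxy]propylidene}-1,2,3,4,4a,5,6,8a-octahydronaphthalen-2-ol | CC[Si](CC)(CC)OCC/C=C1\[C@@]2(C)C=CCC(C)(C)[C@H]2CC[C@@]1(C)O | intermediate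
13 | (1R,2R,4aR,8aS)-2,5,5,8a-tetramethyl-1-{3-[(triethylsilyl)oxy]propyl}decahydronaphthalen-2-ol | CC[Si](CC)(CC)OCCC[C@@H]1[C@@]2(C)CCCC(C)(C)[C@H]2CC[C@@]1(C)O | intermediate
14 | triethyl{[(1R,2R,4aR,8aS)-2,5,5,8a-tetramethyl-1-{3-[(triethylsilyl)oxy]propyl}decahydronaphthalen-2-yl]oxy}silane | CC[Si](CC)(CC)OCCC[C@@H]1[C@@]2(C)CCCC(C)(C)[C@H]2CC[C@@]1(C)O[Si](CC)(CC)CC | intermediate
15 | 3-[(1R,2R,4aR,8aS)-2,5,5,8a-tetramethyl-2-[(triethylsilyl)oxy]decahydronaphthalen-1-yl]propanal | O=CCC[C@@H]1[C@@]2(C)CCCC(C)(C)[C@H]2CC[C@@]1(C)O[Si](CC)(CC)CC | intermediate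
16 | triethyl{[(1R,2R,4aR,8aS)-1-[(3Z)-4-iodopent-3-en-1-yl]-2,5,5,8a-tetramethyldecahydronaphthalen-2-yl]oxy}silane | C/C(I)=C/CC[C@@H]1[C@@]2(C)CCCC(C)(C)[C@H]2CC[C@@]1(C)O[Si](CC)(CC)CC | intermediate
17 | (2E)-1-bromo-3,7-dimethylocta-2,6-diene (geranyl bromide) | CC(C)=CCC/C(C)=C/CBr | starting material
18 | bis(4,4,5,5-tetramethyl-1,3,2-dioxaborolan-2-yl)methane | CC1(C)OB(CB2OC(C)(C)C(C)(C)O2)OC1(C)C | starting material
19 | 2-[(3E)-4,8-dimethylnona-3,7-dien-1-yl]-4,4,5,5-tetramethyl-1,3,2-dioxaborolane (homogeranyl pinacolboronate) | CC(C)=CCC/C(C)=C/CCB1OC(C)(C)C(C)(C)O1 | intermediate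
20 | (Z)-alkenyllithium from 16 (lithium in place of iodine at C14, cis to C12) | C/C([Li])=C/CC[C@@H]1[C@@]2(C)CCCC(C)(C)[C@H]2CC[C@@]1(C)O[Si](CC)(CC)CC | intermediate (not isolated)
21 | lithium boronate complex: boron carries the pinacolato group, the homogeranyl group and the (Z)-alkenyl group of 20 | [Li+].C/C(=C/CC[C@@H]1[C@@]2(C)CCCC(C)(C)[C@H]2CC[C@@]1(C)O[Si](CC)(CC)CC)[B-]3(CC/C=C(\C)CCC=C(C)C)OC(C)(C)C(C)(C)O3 | intermediate (not isolated)
22 | β-iodoalkyl pinacolboronate (iodine on C13, boron and C15 on C14, anti adduct; one of the two C13/C14 diastereomers, both of which eliminate to 23) | CC1(C)OB(OC1(C)C)[C@](C)(CC/C=C(\C)CCC=C(C)C)[C@@H](I)CC[C@@H]2[C@@]3(C)CCCC(C)(C)[C@H]3CC[C@@]2(C)O[Si](CC)(CC)CC | intermediate (not isolated)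
23 | triethyl{[(1R,2R,4aR,8aS)-2,5,5,8a-tetramethyl-1-[(3E,7E)-4,8,12-trimethyltrideca-3,7,11-trien-1-yl]decahydronaphthalen-2-yl]oxy}silane | CC(C)=CCC/C(C)=C/CC/C(C)=C/CC[C@@H]1[C@@]2(C)CCCC(C)(C)[C@H]2CC[C@@]1(C)O[Si](CC)(CC)CC | intermediate
24 | (1R,2R,4aR,8aS)-2,5,5,8a-tetramethyl-1-[(3E,7E)-4,8,12-trimethyltrideca-3,7,11-trien-1-yl]decahydronaphthalen-2-ol | CC(C)=CCC/C(C)=C/CC/C(C)=C/CC[C@@H]1[C@@]2(C)CCCC(C)(C)[C@H]2CC[C@@]1(C)O | target

Total step count: 16. Longest linear sequence: 15 steps (steps 1–13, 15 and 16, from (R)-α-ionone).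

Steps most likely to fail

Step 9 (Heck closure of ring B). Carbopalladation onto the fully substituted C10, which is shielded by the axial methyl on C4, may be too slow, so that reduction of the vinyl–palladium bond or migration of double bonds takes over. The fallback replaces the palladium insertion by a radical conjugate addition and sets out from 11. Allylic oxidation of the C2 methylene (CrO3·3,5-dimethylpyrazole, CH2Cl2, −20 °C) should give the ring-A enone (4R)-4-[(3R,4Z)-3-hydroxy-4-iodo-3-methyl-7-[(triethylsilyl)oxy]hept-4-en-1-yl]-3,5,5-trimethylcyclohex-2-en-1-one F1. Bu3SnH/AIBN (benzene, 80 °C, slow addition) should generate the C9 vinyl radical, which adds 6-exo to C10, now the β-carbon of an enone, from the tether face, and so gives the cis-fused ketone (4aR,7R,8E,8aS)-7-hydroxy-4,4,7,8a-tetramethyl-8-{3-[(triethylsilyl)oxy]propylidene}octahydronaphthalen-2(1H)-one F2. Condensation with tosylhydrazine gives the tosylhydrazone of F2 F3, and catecholborane/NaOAc removes the C2 carbonyl to give (1E,2R,4aR,8aS)-2,5,5,8a-tetramethyl-1-{3-[(triethylsilyl)oxy]propylidene}decahydronaphthalen-2-ol F4. Hydrogenation under the conditions of step 10 comes back to the route at 13.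

Step 15 (key step). The 1,2-shift may be incomplete, or iodine may attack the trisubstituted alkenes, or the boronate may lose its alkenyl group by protonation. The fallback is a retentive cross-coupling on the opposite iodide isomer and sets out from 15. Ohira–Bestmann homologation (dimethyl (1-diazo-2-oxopropyl)phosphonate, K2CO3, MeOH) should give the terminal alkyne {[(1R,2R,4aR,8aS)-1-(but-3-yn-1-yl)-2,5,5,8a-tetramethyldecahydronaphthalen-2-yl]oxy}triethylsilane F5. n-BuLi then MeI gives the methyl alkyne {[(1R,2R,4aR,8aS)-2,5,5,8a-tetramethyl-1-(pent-3-yn-1-yl)decahydronaphthalen-2-yl]oxy}triethylsilane F6. Hydrozirconation with excess Cp2Zr(H)Cl (THF, 50 °C, zirconium on the methyl-bearing carbon) and iodinolysis give the (E)-iodide triethyl{[(1R,2R,4aR,8aS)-1-[(3E)-4-iodopent-3-en-1-yl]-2,5,5,8a-tetramethyldecahydronaphthalen-2-yl]oxy}silane F7. Suzuki–Miyaura coupling of F7 with 19 (Pd(OAc)2, SPhos, K3PO4, toluene/H2O, 80 °C) forms the same C14–C15 bond with retention and comes back to the route at 23.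

Step 13 (iodo-olefination). The α-iodo ylide may decompose before it reacts, or the Z selectivity may erode. The fallback builds the (Z)-haloalkene by cross-coupling and sets out from 15. The first stage of the Corey–Fuchs reaction (CBr4, PPh3, CH2Cl2, 0 °C) gives the dibromoalkene {[(1R,2R,4aR,8aS)-1-(4,4-dibromobut-3-en-1-yl)-2,5,5,8a-tetramethyldecahydronaphthalen-2-yl]oxy}triethylsilane F8. Trans-selective Negishi monomethylation (MeZnCl, PdCl2(DPEphos), THF) replaces the bromine trans to the chain and gives the (Z)-bromoalkene {[(1R,2R,4aR,8aS)-1-[(3Z)-4-bromopent-3-en-1-yl]-2,5,5,8a-tetramethyldecahydronaphthalen-2-yl]oxy}triethylsilane F9. Bromine–lithium exchange with t-BuLi at −78 °C comes back to the route at the vinyllithium 20 inside step 15.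

Further compounds
F1 | step 9 | (4R)-4-[(3R,4Z)-3-hydroxy-4-iodo-3-methyl-7-[(triethylsilyl)oxy]hept-4-en-1-yl]-3,5,5-trimethylcyclohex-2-en-1-one | CC1=CC(=O)CC(C)(C)[C@H]1CC[C@@](C)(O)/C(I)=C/CCO[Si](CC)(CC)CC
F2 | step 9 | (4aR,7R,8E,8aS)-7-hydroxy-4,4,7,8a-tetramethyl-8-{3-[(triethylsilyl)oxy]propylidene}octahydronaphthalen-2(1H)-one | CC[Si](CC)(CC)OCC/C=C1\[C@@]2(C)CC(=O)CC(C)(C)[C@H]2CC[C@@]1(C)O
F3 | step 9 | N'-[(4aR,7R,8E,8aS)-7-hydroxy-4,4,7,8a-tetramethyl-8-{3-[(triethylsilyl)oxy]propylidene}octahydronaphthalen-2(1H)-ylidene]-4-methylbenzenesulfonohydrazide | CC[Si](CC)(CC)OCC/C=C1\[C@@]2(C)CC(=NNS(=O)(=O)c3ccc(C)cc3)CC(C)(C)[C@H]2CC[C@@]1(C)O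
F4 | step 9 | (1E,2R,4aR,8aS)-2,5,5,8a-tetramethyl-1-{3-[(triethylsilyl)oxy]propylidene}decahydronaphthalen-2-ol | CC[Si](CC)(CC)OCC/C=C1\[C@@]2(C)CCCC(C)(C)[C@H]2CC[C@@]1(C)O
F5 | step 15 | {[(1R,2R,4aR,8aS)-1-(but-3-yn-1-yl)-2,5,5,8a-tetramethyldecahydronaphthalen-2-yl]oxy}triethylsilane | C#CCC[C@@H]1[C@@]2(C)CCCC(C)(C)[C@H]2CC[C@@]1(C)O[Si](CC)(CC)CC
F6 | step 15 | {[(1R,2R,4aR,8aS)-2,5,5,8a-tetramethyl-1-(pent-3-yn-1-yl)decahydronaphthalen-2-yl]oxy}triethylsilane | CC#CCC[C@@H]1[C@@]2(C)CCCC(C)(C)[C@H]2CC[C@@]1(C)O[Si](CC)(CC)CC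
F7 | step 15 | triethyl{[(1R,2R,4aR,8aS)-1-[(3E)-4-iodopent-3-en-1-yl]-2,5,5,8a-tetramethyldecahydronaphthalen-2-yl]oxy}silane | C/C(I)=C\CC[C@@H]1[C@@]2(C)CCCC(C)(C)[C@H]2CC[C@@]1(C)O[Si](CC)(CC)CC
F8 | step 13 | {[(1R,2R,4aR,8aS)-1-(4,4-dibromobut-3-en-1-yl)-2,5,5,8a-tetramethyldecahydronaphthalen-2-yl]oxy}triethylsilane | BrC(Br)=CCC[C@@H]1[C@@]2(C)CCCC(C)(C)[C@H]2CC[C@@]1(C)O[Si](CC)(CC)CC
F9 | step 13 | {[(1R,2R,4aR,8aS)-1-[(3Z)-4-bromopent-3-en-1-yl]-2,5,5,8a-tetramethyldecahydronaphthalen-2-yl]oxy}triethylsilane | C/C(Br)=C/CC[C@@H]1[C@@]2(C)CCCC(C)(C)[C@H]2CC[C@@]1(C)O[Si](CC)(CC)CC
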